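**Retrosynthetic overview**
1. Endgame, C–O bonds only: the α-hydroxy hemiketal comes from epoxidation and hydration of the enol-ether C=C of tetracyclic vinylogous ester 37. Its dihydropyran ring comes from conjugate addition and cyclodehydration of 4-hydroxy-5,6-dimethyl-2-pyrone (34) on the exo-methylene ketone of azulenetrione 33.
2. Seven-membered ring: Nozaki–Hiyama–Kishi closure of a 2-iodoalkene onto an aldehyde (30 → 31), which also delivers the exocyclic methylene used in line 1.
3. Cyclopentenone (key step): Brook-rearrangement-mediated [3+2] annulation of acryloylsilane 16 with the lithium enolate of an isopropyl ketone (22). The enabling feature is in the cyclopentenone ring: the CMe2 carbon lies between the ketone carbon and the tertiary carbinol carbon, and the carbinol carbon is bonded to the enone β-carbon. CMe2/C–OH are therefore the α-carbon and carbonyl carbon of an isopropyl ketone, and O=C–CH=C is an acylsilane whose carbonyl carbon is electrophilic and whose β-carbon turns nucleophilic after the 1,2-silyl shift.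
4. Stereocontrol: the CH(CH3) centre comes from the (S)-Roche ester. The cyclopentenone carbinol carbon is set by a temporary silyloxy stereocentre from (R)-α-hydroxy-γ-butyrolactone, later oxidised to the ring ketone.
5. Ring order: cyclopentenone (step 14) → cycloheptane (step 17) → dihydropyran (step 20); the pyranone ring is purchased.

Key step: step 14

Remark (assumption on the chemistry): the hemiketal carbon, the CH(OH) next to it and the ring-fusion CH can equilibrate (ring–chain tautomerism, enolisation), so their natural configuration is taken to be the thermodynamic one; the route fixes only the cyclopentenone carbinol carbon and the CH(CH3) centre kinetically.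

**Route**

Step 1
Reactants: 1 methyl (S)-3-hydroxy-2-methylpropanoate
Product: 2 methyl (S)-3-[(tert-butyldimethylsilyl)oxy]-2-methylpropanoate
Conditions: TBSCl, imidazole, CH2Cl2, 0 °C → rt
Reagents that add atoms: tert-butyldimethylsilyl chloride, CC(C)(C)[Si](C)(C)Cl
Why: Silylation of the primary alcohol (silyl ether protection) should proceed without touching the stereocentre.

Step 2
Reactants: 2 methyl (S)-3-[(tert-butyldimethylsilyl)oxy]-2-methylpropanoate
Product: 3 (S)-3-[(tert-butyldimethylsilyl)oxy]-2-methylpropanal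
Conditions: DIBAL-H (1.05 equiv), CH2Cl2, −78 °C; Rochelle salt work-up
Reagents that add atoms: none
Why: DIBAL-H half-reduction of the ester stops at the tetrahedral aluminate at −78 °C, and the α-centre should survive the cold, non-basic conditions.

Step 3
Reactants: 3 (S)-3-[(tert-butyldimethylsilyl)oxy]-2-methylpropanal
Product: 4 (R)-tert-butyldimethyl[(2-methylbut-3-yn-1-yl)oxy]silane
Conditions: dimethyl (1-diazo-2-oxopropyl)phosphonate, K2CO3, MeOH, 0 °C → rt
Reagents that add atoms: dimethyl (1-diazo-2-oxopropyl)phosphonate, COP(=O)(OC)C(=[N+]=[N-])C(C)=O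
Why: Seyferth–Gilbert homologation with the Ohira–Bestmann reagent converts the aldehyde into the terminal alkyne under conditions commonly used for α-methyl-β-silyloxy aldehydes (the descriptor changes only through CIP priorities).

Step 4
Reactants: 4 (R)-tert-butyldimethyl[(2-methylbut-3-yn-1-yl)oxy]silane
Product: 6 (S)-tert-butyl[(3-iodo-2-methylbut-3-en-1-yl)oxy]dimethylsilane, via iodoalkenylborane 5 (not isolated)
Conditions: B-iodo-9-BBN, pentane, −20 → 0 °C; then AcOH, 0 °C
Reagents that add atoms: B-iodo-9-borabicyclo[3.3.1]nonane, IB1C2CCCC1CCC2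
Why: syn-Iodoboration of the terminal alkyne (boron to the terminal carbon, iodine to the internal one) followed by protodeboronation with acetic acid should give the 2-iodo-1-alkene, the Markovnikov HI adduct.

Step 5
Reactants: 6 (S)-tert-butyl[(3-iodo-2-methylbut-3-en-1-yl)oxy]dimethylsilane
Product: 7 (S)-3-iodo-2-methylbut-3-en-1-ol
Conditions: TBAF, THF, 0 °C
Reagents that add atoms: none
Why: Fluoride-induced desilylation of a primary TBS ether is routine and leaves the vinyl iodide intact.

Step 6
Reactants: 7 (S)-3-iodo-2-methylbut-3-en-1-ol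
Product: 8 (S)-3-iodo-2-methylbut-3-enal
Conditions: Dess–Martin periodinane, NaHCO3, CH2Cl2, 0 °C; used at once
Reagents that add atoms: none
Why: Buffered Dess–Martin oxidation is non-basic, which should keep the allylic α-stereocentre of this β,γ-unsaturated aldehyde intact if it is carried on immediately.

Step 7
Reactants: 9 ethyl vinyl ether
Product: 12 1-(tert-butyldimethylsilyl)ethan-1-one, via (1-ethoxyvinyl)lithium 10 (not isolated), via silyl enol ether 11 (not isolated)
Conditions: t-BuLi, THF, −78 → 0 °C; TBSCl, −78 °C → rt; 1 M HCl, acetone, rt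
Reagents that add atoms: tert-butyldimethylsilyl chloride, CC(C)(C)[Si](C)(C)Cl; water, O
Why: α-Lithiation of the enol ether gives an acyl anion equivalent that is silylated at carbon, and acid hydrolysis of the enol ether unveils the acylsilane.

Step 8
Reactants: 12 1-(tert-butyldimethylsilyl)ethan-1-one; 8 (S)-3-iodo-2-methylbut-3-enal
Product: 14 (4S)-1-(tert-butyldimethylsilyl)-3-hydroxy-5-iodo-4-methylhex-5-en-1-one (both C3 epimers), via lithium enolate 13 (not isolated)
Conditions: LDA, THF, −78 °C; then 8, −78 °C; aq. NH4Cl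
Reagents that add atoms: none
Why: Aldol addition of the acylsilane lithium enolate at −78 °C should outrun enolisation of the aldehyde, and the new carbinol centre is removed in step 9.

Step 9
Reactants: 14 (4S)-1-(tert-butyldimethylsilyl)-3-hydroxy-5-iodo-4-methylhex-5-en-1-one
Product: 16 (4S,2E)-1-(tert-butyldimethylsilyl)-5-iodo-4-methylhexa-2,5-dien-1-one, via mesylate 15 (not isolated)
Conditions: MsCl, Et3N, CH2Cl2, −20 → 0 °C
Reagents that add atoms: none
Why: Mesylation followed by E1cB elimination through the acylsilane enolate should give the (E)-acryloylsilane under amine conditions mild enough to spare the doubly allylic CH(CH3) centre.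

Step 10
Reactants: 17 (R)-3-hydroxydihydrofuran-2(3H)-one
Product: 18 (R)-2,4-dihydroxy-N-methoxy-N-methylbutanamide
Conditions: MeNHOMe·HCl, AlMe3, CH2Cl2, 0 °C → rt
Reagents that add atoms: N,O-dimethylhydroxylamine hydrochloride, CNOC.Cl
Why: Weinreb aminolysis of the lactone with the aluminium amide opens the ring without touching the α-stereocentre, as is known for α-hydroxy lactones.

Step 11
Reactants: 18 (R)-2,4-dihydroxy-N-methoxy-N-methylbutanamide
Product: 19 (R)-N-methoxy-N-methyl-2,4-bis(triethylsilyloxy)butanamide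
Conditions: TESCl (2.5 equiv), imidazole, DMF, 0 °C → rt
Reagents that add atoms: chlorotriethylsilane, CC[Si](Cl)(CC)CC
Why: Bis-silylation blocks relactonisation and installs the non-chelating silyloxy group needed for Felkin control in step 14.

Step 12
Reactants: 19 (R)-N-methoxy-N-methyl-2,4-bis(triethylsilyloxy)butanamide
Product: 20 (R)-2-methyl-4,6-bis(triethylsilyloxy)hex-1-en-3-one
Conditions: isopropenylmagnesium bromide, THF, −20 → 0 °C; cold aq. NH4Cl
Reagents that add atoms: isopropenylmagnesium bromide, CC(=C)[Mg]Br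
Why: Weinreb ketone synthesis, where the chelated tetrahedral intermediate prevents over-addition and the cold quench avoids conjugate addition of the liberated amine.

Step 13
Reactants: 20 (R)-2-methyl-4,6-bis(triethylsilyloxy)hex-1-en-3-one
Product: 21 (R)-dimethyl{[2-methyl-4,6-bis(triethylsilyloxy)hex-2-en-3-yl]oxy}phenylsilane
Conditions: PhMe2SiH, RhCl(PPh3)3 (1 mol %), THF, 50 °C
Reagents that add atoms: dimethylphenylsilane, C[SiH](C)c1ccccc1
Why: Rh-catalysed 1,4-hydrosilylation of an enone with a monohydrosilane gives the fully substituted silyl enol ether regiospecifically, so the α-silyloxy CH is never deprotonated.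

Step 14
Reactants: 21 (R)-dimethyl{[2-methyl-4,6-bis(triethylsilyloxy)hex-2-en-3-yl]oxy}phenylsilane; 16 (4S,2E)-1-(tert-butyldimethylsilyl)-5-iodo-4-methylhexa-2,5-dien-1-one
Product: 26 tert-butyl{[(3S,4R)-4-[(1R)-1,3-bis(triethylsilyloxy)propyl]-3-[(2S)-3-iodobut-3-en-2-yl]-5,5-dimethyl-4-(trimethylsilyloxy)cyclopent-1-en-1-yl]oxy}dimethylsilane, via lithium enolate 22 (not isolated), via silyl alkoxide adduct 23 (not isolated), via siloxyallyllithium 24 (not isolated), via lithium cyclopentenolate 25 (not isolated)
Conditions: MeLi, THF, 0 °C; then 16, −78 → −30 °C; then TMSCl, −30 → 0 °C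
Reagents that add atoms: chlorotrimethylsilane, C[Si](C)(C)Cl
Why: The enolate carbon (the future CMe2) adds 1,2 to the acylsilane carbonyl, the α-silyl alkoxide undergoes a 1,2-Brook shift to a siloxyallyl anion, and its γ-carbon attacks the ketone carbonyl regenerated by the first addition, so the C(=O)–CMe2 bond and the bond from the future enone β-carbon to the carbinol carbon form in one flask. The closest known reaction type is the Brook-rearrangement-mediated [3+2] annulation of acryloylsilanes with ketone lithium enolates, whose precedent lies with β-heteroatom acryloylsilanes and methyl ketone enolates; here the partners are a β-alkyl acryloylsilane and a fully substituted enolate. The cyclopentene closes by 5-exo-trig attack of the allyl anion terminus on the C=O (or through the vinylcyclopropanolate and its oxyanion-accelerated 1,3-shift, which leads to the same ring). The carbinol stereocentre is controlled by the neighbouring silyloxy centre: in the Felkin–Anh transition state the C–OSiEt3 bond stands anti to the incoming carbanion, which should turn the (R) side chain into the (R) carbinol, while the new CH centre beside it (expected trans to the side chain) is erased in step 15. The step needs 1,2- rather than 1,4-addition (secured by the electrophilic acylsilane carbonyl and the branched β-substituent), a regiodefined enolate (secured by its generation from 21) and ring closure faster than proton transfer (aprotic medium until the silyl quench). TMSCl caps the hindered tertiary alkoxide so that no lactol can form from the aldehyde made in step 16.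

Step 15
Reactants: 26 tert-butyl{[(3S,4R)-4-[(1R)-1,3-bis(triethylsilyloxy)propyl]-3-[(2S)-3-iodobut-3-en-2-yl]-5,5-dimethyl-4-(trimethylsilyloxy)cyclopent-1-en-1-yl]oxy}dimethylsilane
Product: 29 (4R)-4-[(1R)-1,3-bis(triethylsilyloxy)propyl]-3-[(2S)-3-iodobut-3-en-2-yl]-5,5-dimethyl-4-(trimethylsilyloxy)cyclopent-2-en-1-one, via selenide 27 (not isolated), via selenoxide 28 (not isolated)
Conditions: PhSeCl, pyridine, CH2Cl2, −78 °C; then 30 % H2O2, 0 °C → rt
Reagents that add atoms: none
Why: α-Selenenylation of the silyl enol ether and selenoxide syn-elimination can only remove the hydrogen on the side-chain-bearing ring carbon, which gives the enone and avoids Pd(0) in the presence of the vinyl iodide.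

Step 16
Reactants: 29 (4R)-4-[(1R)-1,3-bis(triethylsilyloxy)propyl]-3-[(2S)-3-iodobut-3-en-2-yl]-5,5-dimethyl-4-(trimethylsilyloxy)cyclopent-2-en-1-one
Product: 30 (3R)-3-[(1R)-2-[(2S)-3-iodobut-3-en-2-yl]-5,5-dimethyl-4-oxo-1-(trimethylsilyloxy)cyclopent-2-en-1-yl]-3-(triethylsilyloxy)propanal
Conditions: (COCl)2, DMSO, CH2Cl2, −78 → −30 °C; then Et3N, −78 → 0 °C
Reagents that add atoms: none
Why: Under Swern conditions primary triethylsilyl ethers are cleaved by the chlorosulfonium salt and oxidised directly to aldehydes, while the hindered secondary TES and tertiary TMS ethers should remain.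

Step 17
Reactants: 30 (3R)-3-[(1R)-2-[(2S)-3-iodobut-3-en-2-yl]-5,5-dimethyl-4-oxo-1-(trimethylsilyloxy)cyclopent-2-en-1-yl]-3-(triethylsilyloxy)propanal
Product: 31 (3aR,4R,8R)-6-hydroxy-3,3,8-trimethyl-7-methylidene-4-(triethylsilyloxy)-3a-(trimethylsilyloxy)-3a,4,5,6,7,8-hexahydroazulen-2(3H)-one (both C6 epimers)
Conditions: CrCl2 (8 equiv), NiCl2 (2 mol %), degassed DMSO, 0.005 M, rt
Reagents that add atoms: none
Why: Nozaki–Hiyama–Kishi reaction: the alkenylchromium(III) species adds chemoselectively to the aldehyde (ketone and enone tolerated) in a 7-exo-trig closure, and the new carbinol centre is oxidised away in step 19.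

Step 18
Reactants: 31 (3aR,4R,8R)-6-hydroxy-3,3,8-trimethyl-7-methylidene-4-(triethylsilyloxy)-3a-(trimethylsilyloxy)-3a,4,5,6,7,8-hexahydroazulen-2(3H)-one
Product: 32 (3aR,4R,8R)-3a,4,6-trihydroxy-3,3,8-trimethyl-7-methylidene-3a,4,5,6,7,8-hexahydroazulen-2(3H)-one (both C6 epimers)
Conditions: HF·pyridine, pyridine, THF, 0 °C → rt
Reagents that add atoms: none
Why: Buffered HF·pyridine removes both silyl ethers without base, which protects the β-hydroxy ketone from retro-aldol cleavage.

Step 19
Reactants: 32 (3aR,4R,8R)-3a,4,6-trihydroxy-3,3,8-trimethyl-7-methylidene-3a,4,5,6,7,8-hexahydroazulen-2(3H)-one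
Product: 33 (3aR,8S)-3a-hydroxy-3,3,8-trimethyl-7-methylidene-3a,5,7,8-tetrahydroazulene-2,4,6(3H)-trione
Conditions: IBX (3 equiv), DMSO, rt; used directly
Reagents that add atoms: none
Why: IBX oxidises the allylic and the secondary alcohol to ketones and is known to convert secondary/tertiary 1,2-diols into α-ketols without C–C cleavage.

Step 20
Reactants: 33 (3aR,8S)-3a-hydroxy-3,3,8-trimethyl-7-methylidene-3a,5,7,8-tetrahydroazulene-2,4,6(3H)-trione; 34 4-hydroxy-5,6-dimethyl-2H-pyran-2-one
Product: 37 tetracyclic vinylogous ester (the target skeleton with an enol-ether C=C between the former hemiketal carbon and the neighbouring CH and no OH on either), via Michael adduct 35 (not isolated), via keto hemiketal 36 (not isolated)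
Conditions: 34 (1.5 equiv), CF3CH2OH, 40 °C; then PPTS (10 mol %), 4 Å MS, PhMe, 40 °C
Reagents that add atoms: none
Why: Michael addition of the nucleophilic C3 of the 4-hydroxy-2-pyrone to the exo-methylene ketone and cyclodehydration of the pyrone OH onto the 1,3-diketone carbonyl gives the conjugated vinylogous ester, with the ring-fusion CH set trans to the neighbouring methyl group by protonation under equilibrating, non-basic conditions.

Step 21
Reactants: 37 tetracyclic vinylogous ester
Product: 39 CNP0525404.1 (target), via epoxide 38 (not isolated)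
Conditions: DMDO, acetone/CH2Cl2, −20 → 0 °C; then H2O/THF, rt
Reagents that add atoms: dimethyldioxirane, CC1(C)OO1; water, O
Why: DMDO epoxidation of the β-alkoxy enone C=C (as known for chromones and dihydropyranones) is expected anti to the pyran CH2 of the adjacent ring-fusion carbon, and anti hydrolytic opening of the alkoxy epoxide at the ketal carbon gives the trans α-hydroxy hemiketal; the hemiketal carbon and the epimerisable CH(OH) can settle to the thermodynamic configuration.

**Compound list**
1 | methyl (S)-3-hydroxy-2-methylpropanoate | COC(=O)[C@@H](C)CO | starting material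
2 | methyl (S)-3-[(tert-butyldimethylsilyl)oxy]-2-methylpropanoate | COC(=O)[C@@H](C)CO[Si](C)(C)C(C)(C)C | intermediate
3 | (S)-3-[(tert-butyldimethylsilyl)oxy]-2-methylpropanal | O=C[C@@H](C)CO[Si](C)(C)C(C)(C)C | intermediate
4 | (R)-tert-butyldimethyl[(2-methylbut-3-yn-1-yl)oxy]silane | C#C[C@@H](C)CO[Si](C)(C)C(C)(C)C | intermediate
5 | 9-[(1Z,3S)-4-[(tert-butyldimethylsilyl)oxy]-2-iodo-3-methylbut-1-en-1-yl]-9-borabicyclo[3.3.1]nonane | CC(C)(C)[Si](C)(C)OC[C@H](C)/C(I)=C/B1C2CCCC1CCC2 | intermediate (not isolated)
6 | (S)-tert-butyl[(3-iodo-2-methylbut-3-en-1-yl)oxy]dimethylsilane | C=C(I)[C@@H](C)CO[Si](C)(C)C(C)(C)C | intermediate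
7 | (S)-3-iodo-2-methylbut-3-en-1-ol | C=C(I)[C@@H](C)CO | intermediate
8 | (S)-3-iodo-2-methylbut-3-enal | C=C(I)[C@@H](C)C=O | intermediate
9 | ethyl vinyl ether | C=COCC | starting material
10 | (1-ethoxyvinyl)lithium | [Li]C(=C)OCC | intermediate (not isolated)
11 | tert-butyl(1-ethoxyvinyl)dimethylsilane | C=C(OCC)[Si](C)(C)C(C)(C)C | intermediate (not isolated)
12 | 1-(tert-butyldimethylsilyl)ethan-1-one | CC(=O)[Si](C)(C)C(C)(C)C | intermediate
13 | lithium 1-(tert-butyldimethylsilyl)ethen-1-olate | C=C(O[Li])[Si](C)(C)C(C)(C)C | intermediate (not isolated)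
14 | (4S)-1-(tert-butyldimethylsilyl)-3-hydroxy-5-iodo-4-methylhex-5-en-1-one (both C3 epimers) | C=C(I)[C@@H](C)C(O)CC(=O)[Si](C)(C)C(C)(C)C | intermediate
15 | (3S)-6-(tert-butyldimethylsilyl)-2-iodo-3-methyl-6-oxohex-1-en-4-yl methanesulfonate | C=C(I)[C@@H](C)C(OS(C)(=O)=O)CC(=O)[Si](C)(C)C(C)(C)C | intermediate (not isolated)
16 | (4S,2E)-1-(tert-butyldimethylsilyl)-5-iodo-4-methylhexa-2,5-dien-1-one | C=C(I)[C@@H](C)/C=C/C(=O)[Si](C)(C)C(C)(C)C | intermediate
17 | (R)-3-hydroxydihydrofuran-2(3H)-one [(R)-α-hydroxy-γ-butyrolactone] | O=C1OCC[C@H]1O | starting material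
18 | (R)-2,4-dihydroxy-N-methoxy-N-methylbutanamide | CON(C)C(=O)[C@H](O)CCO | intermediate
19 | (R)-N-methoxy-N-methyl-2,4-bis(triethylsilyloxy)butanamide | CON(C)C(=O)[C@H](O[Si](CC)(CC)CC)CCO[Si](CC)(CC)CC | intermediate
20 | (R)-2-methyl-4,6-bis(triethylsilyloxy)hex-1-en-3-one | C=C(C)C(=O)[C@H](O[Si](CC)(CC)CC)CCO[Si](CC)(CC)CC | intermediate
21 | (R)-dimethyl{[2-methyl-4,6-bis(triethylsilyloxy)hex-2-en-3-yl]oxy}phenylsilane | CC(C)=C(O[Si](C)(C)c1ccccc1)[C@H](O[Si](CC)(CC)CC)CCO[Si](CC)(CC)CC | intermediate
22 | lithium (R)-2-methyl-4,6-bis(triethylsilyloxy)hex-2-en-3-olate | CC(C)=C(O[Li])[C@H](O[Si](CC)(CC)CC)CCO[Si](CC)(CC)CC | intermediate (not isolated)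
23 | lithium α-silyl alkoxide from addition of the enolate carbon of 22 to the carbonyl of 16 (both epimers at the new carbinol carbon) | C=C(I)[C@@H](C)/C=C/C(O[Li])([Si](C)(C)C(C)(C)C)C(C)(C)C(=O)[C@H](O[Si](CC)(CC)CC)CCO[Si](CC)(CC)CC | intermediate (not isolated)
24 | siloxyallyllithium formed from 23 by 1,2-Brook shift (lithium on the carbon next to CH(CH3)) | C=C(I)[C@@H](C)C([Li])/C=C(/O[Si](C)(C)C(C)(C)C)C(C)(C)C(=O)[C@H](O[Si](CC)(CC)CC)CCO[Si](CC)(CC)CC | intermediate (not isolated)
25 | lithium alkoxide of the cyclised product (26 with OLi in place of OSiMe3) | CC[Si](CC)(CC)OCC[C@@H](O[Si](CC)(CC)CC)[C@@]1(O[Li])[C@@H](C=C(O[Si](C)(C)C(C)(C)C)C1(C)C)[C@H](C)C(I)=C | intermediate (not isolated)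
26 | tert-butyl{[(3S,4R)-4-[(1R)-1,3-bis(triethylsilyloxy)propyl]-3-[(2S)-3-iodobut-3-en-2-yl]-5,5-dimethyl-4-(trimethylsilyloxy)cyclopent-1-en-1-yl]oxy}dimethylsilane | CC[Si](CC)(CC)OCC[C@@H](O[Si](CC)(CC)CC)[C@@]1(O[Si](C)(C)C)[C@@H](C=C(O[Si](C)(C)C(C)(C)C)C1(C)C)[C@H](C)C(I)=C | intermediate
27 | 2-(phenylselanyl)cyclopentanone from 26 (selenium on the CH between the ketone and the side-chain carbon) | CC[Si](CC)(CC)OCC[C@@H](O[Si](CC)(CC)CC)[C@@]1(O[Si](C)(C)C)[C@@H](C([Se]c2ccccc2)C(=O)C1(C)C)[C@H](C)C(I)=C | intermediate (not isolated)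
28 | selenoxide of 27 | CC[Si](CC)(CC)OCC[C@@H](O[Si](CC)(CC)CC)[C@@]1(O[Si](C)(C)C)[C@@H](C([Se](=O)c2ccccc2)C(=O)C1(C)C)[C@H](C)C(I)=C | intermediate (not isolated)
29 | (4R)-4-[(1R)-1,3-bis(triethylsilyloxy)propyl]-3-[(2S)-3-iodobut-3-en-2-yl]-5,5-dimethyl-4-(trimethylsilyloxy)cyclopent-2-en-1-one | CC[Si](CC)(CC)OCC[C@@H](O[Si](CC)(CC)CC)[C@@]1(O[Si](C)(C)C)C(=CC(=O)C1(C)C)[C@H](C)C(I)=C | intermediate
30 | (3R)-3-[(1R)-2-[(2S)-3-iodobut-3-en-2-yl]-5,5-dimethyl-4-oxo-1-(trimethylsilyloxy)cyclopent-2-en-1-yl]-3-(triethylsilyloxy)propanal | O=CC[C@@H](O[Si](CC)(CC)CC)[C@@]1(O[Si](C)(C)C)C(=CC(=O)C1(C)C)[C@H](C)C(I)=C | intermediate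
31 | (3aR,4R,8R)-6-hydroxy-3,3,8-trimethyl-7-methylidene-4-(triethylsilyloxy)-3a-(trimethylsilyloxy)-3a,4,5,6,7,8-hexahydroazulen-2(3H)-one (both C6 epimers) | OC1C[C@@H](O[Si](CC)(CC)CC)[C@@]2(O[Si](C)(C)C)C(=CC(=O)C2(C)C)[C@H](C)C1=C | intermediate
32 | (3aR,4R,8R)-3a,4,6-trihydroxy-3,3,8-trimethyl-7-methylidene-3a,4,5,6,7,8-hexahydroazulen-2(3H)-one (both C6 epimers) | OC1C[C@@H](O)[C@@]2(O)C(=CC(=O)C2(C)C)[C@H](C)C1=C | intermediate
33 | (3aR,8S)-3a-hydroxy-3,3,8-trimethyl-7-methylidene-3a,5,7,8-tetrahydroazulene-2,4,6(3H)-trione | O=C1CC(=O)[C@@]2(O)C(=CC(=O)C2(C)C)[C@H](C)C1=C | intermediate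
34 | 4-hydroxy-5,6-dimethyl-2H-pyran-2-one | Cc1oc(=O)cc(O)c1C | starting material
35 | Michael adduct: 33 with a (4-hydroxy-5,6-dimethyl-2-oxo-2H-pyran-3-yl)methyl group on the former methylidene-bearing carbon, trans to the methyl group (7R,8R) | Cc1oc(=O)c(C[C@H]2C(=O)CC(=O)[C@@]3(O)C(=CC(=O)C3(C)C)[C@@H]2C)c(O)c1C | intermediate (not isolated)
36 | keto hemiketal: the target without the OH on the carbon between the hemiketal carbon and the ring ketone | Cc1oc(=O)c2c(c1C)O[C@]1(O)CC(=O)[C@@]3(O)C(=CC(=O)C3(C)C)[C@H](C)[C@H]1C2 | intermediate (not isolated)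
37 | tetracyclic vinylogous ester: 36 minus water, C=C between the former hemiketal carbon and the adjacent CH; (R) at the tertiary carbinol, (R) at CH(CH3), (R) at the ring-fusion CH | Cc1oc(=O)c2c(c1C)OC1=CC(=O)[C@@]3(O)C(=CC(=O)C3(C)C)[C@H](C)[C@H]1C2 | intermediate
38 | epoxide of 37 across the enol-ether C=C, oxygen anti to the pyran CH2 at the ring-fusion carbon | Cc1oc(=O)c2c(c1C)O[C@]13O[C@@H]3C(=O)[C@@]4(O)C(=CC(=O)C4(C)C)[C@H](C)[C@H]1C2 | intermediate (not isolated)
39 | CNP0525404.1: hemiketal carbon (S), CH(OH) (R), tertiary carbinol (R), CH(CH3) (R), ring-fusion CH (R) | Cc1oc(=O)c2c(c1C)O[C@]1(O)[C@H](O)C(=O)[C@@]3(O)C(=CC(=O)C3(C)C)[C@H](C)[C@H]1C2 | target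

**Step count**
Total: 21 steps. Longest linear sequence: 16 steps (steps 1–6, 8, 9, 14–21).

**Three steps most likely to fail**

Step 14. The fully substituted enolate 22 may add too slowly to the hindered acylsilane carbonyl, so that conjugate addition or proton transfer from the doubly allylic CH(CH3) of 16 takes over, or the Brook anion may be protonated before it closes the ring. The fallback runs the same annulation with the enolate class that has direct precedent and adds the geminal methyl groups afterwards. It sets out from Weinreb amide 19 and acylsilane 16. MeMgBr converts 19 into the methyl ketone (R)-3,5-bis(triethylsilyloxy)pentan-2-one F1. LDA deprotonates F1 at the methyl group, and addition to 16, Brook shift, ring closure and TMSCl quench should give the cyclopentenyl silyl ether lacking the two ring methyl groups, F2. PhSeCl then H2O2 gives the 5-unsubstituted cyclopentenone F3. LiHMDS/MeI at −78 °C gives the 5-methyl cyclopentenone F4 (loss of the β-silyloxy group from this cross-conjugated enolate would require a cyclopentadienone), and a second LiHMDS/MeI round completes the quaternary carbon and rejoins the route at 29.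

Step 20. In trione 33 the CH(CH3) hydrogen is allylic to two enones, so the exocyclic double bond may migrate into conjugation with loss of that stereocentre, and the enolised 1,3-dione may add to the methylene ketone of a second molecule before the pyrone does. The fallback closes the pyran ring while the second ring ketone is still a silyl ether. It sets out from allylic alcohol 31. MnO2 oxidises only the allylic alcohol to the exo-methylene ketone F4a, written here as the bis-silyl methylene ketone F5. Pyrone 34 adds in the same Michael sense and the adduct closes to the silylated hemiketal F6. HF·pyridine removes both silyl groups to give the hemiketal diol F7. IBX oxidises the remaining secondary alcohol to keto hemiketal 36, which loses water with PPTS and rejoins the route at 37.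

Step 21. The push–pull C=C of 37 may react too slowly with DMDO, so that oxidation of the pyrone ring or over-oxidation competes, and the epoxide may open to give ring-cleaved products. The fallback puts the oxygen on before the pyran ring exists. It sets out from trione 33, whose enolised 1,3-dione CH2 is hydroxylated with DMDO at −40 °C (Davis oxaziridine as alternative oxidant) to the 2-hydroxy-1,3-dione F8 (epimers and enol forms at the new CH(OH)). Conjugate addition of 34 to F8 and spontaneous hemiketalisation under thermodynamic control then gives 39 directly.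

Further compounds
F1 | step 14 | (R)-3,5-bis(triethylsilyloxy)pentan-2-one | CC(=O)[C@H](O[Si](CC)(CC)CC)CCO[Si](CC)(CC)CC
F2 | step 14 | analogue of 26 without the two ring methyl groups (CH2 between the silyl enol ether carbon and the carbinol carbon) | CC[Si](CC)(CC)OCC[C@@H](O[Si](CC)(CC)CC)[C@@]1(O[Si](C)(C)C)[C@@H](C=C(O[Si](C)(C)C(C)(C)C)C1)[C@H](C)C(I)=C
F3 | step 14 | (4S)-4-[(1R)-1,3-bis(triethylsilyloxy)propyl]-3-[(2S)-3-iodobut-3-en-2-yl]-4-(trimethylsilyloxy)cyclopent-2-en-1-one | CC[Si](CC)(CC)OCC[C@@H](O[Si](CC)(CC)CC)[C@@]1(O[Si](C)(C)C)C(=CC(=O)C1)[C@H](C)C(I)=C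
F4 | step 14 | 5-methyl derivative of F3 (both epimers at the methylated carbon) | CC[Si](CC)(CC)OCC[C@@H](O[Si](CC)(CC)CC)[C@@]1(O[Si](C)(C)C)C(=CC(=O)C1C)[C@H](C)C(I)=C
F5 | step 20 | (3aR,4R,8S)-3,3,8-trimethyl-7-methylidene-4-(triethylsilyloxy)-3a-(trimethylsilyloxy)-3a,4,5,7,8-pentahydroazulene-2,6(3H)-dione (the exo-methylene ketone from 31, called F4a in the running text) | O=C1C[C@@H](O[Si](CC)(CC)CC)[C@@]2(O[Si](C)(C)C)C(=CC(=O)C2(C)C)[C@H](C)C1=C
F6 | step 20 | hemiketal adduct of F5 and 34: skeleton of 36 with CH(OSiEt3) in place of the ring ketone and OSiMe3 on the tertiary carbinol | Cc1oc(=O)c2c(c1C)O[C@]1(O)C[C@@H](O[Si](CC)(CC)CC)[C@@]3(O[Si](C)(C)C)C(=CC(=O)C3(C)C)[C@H](C)[C@H]1C2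
F7 | step 20 | desilylated F6 (secondary and tertiary OH free) | Cc1oc(=O)c2c(c1C)O[C@]1(O)C[C@@H](O)[C@@]3(O)C(=CC(=O)C3(C)C)[C@H](C)[C@H]1C2
F8 | step 21 | (3aR,8S)-3a,5-dihydroxy-3,3,8-trimethyl-7-methylidene-3a,5,7,8-tetrahydroazulene-2,4,6(3H)-trione (epimers at the new CH(OH)) | O=C1C(O)C(=O)[C@@]2(O)C(=CC(=O)C2(C)C)[C@H](C)C1=C
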